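The data are calculated from invented constants; noise was put on by code.

Slowness is a help here: Sunday's flask took 8.00 h to reach a reading of 26.4%, so a mean of its partner fraction can stand in for integration.

| flask | substrate | partner | free catalyst | remark | time |
|---|---|---|---|---|---|
| Sunday's | 19 mM | 24.7 mM | 34 µM | run made earlier |  |
| green | 30 mM | 24.7 mM | 51 µM |  | 12 h |
| violet | 19 mM | 24.7 mM | 51 µM |  | 12 h |
| blue | 12 mM | 24.7 mM | 51 µM |  | 12 h |
| red | 5.0 mM | 24.7 mM | 51 µM |  | 12 h |
| teal | 10 mM | 24.7 mM | 51 µM |  | 12 h |

Sunday's run (percent of the substrate charged): time / h: target / % = 0.500: 1.5; 1.00: 5.0; 1.50: 5.1; 2.50: 10.4; 4.00: 14.5; 8.00: 26.4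

(readings scatter by 1 percentage point)

- a reading or a percentage of target counts all its forms, free or not
- no earlier run changes the charge of free catalyst; that part of a forecast is a guess

* the flasks put in order of amount of target, in percent of the substrate charged, best first, at 12 h (green / violet / blue / red / teal)
* the amount of target, in percent of the substrate charged of the flask you put first, at 12 h
* the amount of target, in percent of the substrate charged of the flask you put last, at 12 h

**What do you take from Sunday's run?**
I assume that one partner goes with one substrate and that the rate follows both fractions. Then the natural logarithm of one over the substrate fraction left, divided by the time and by the mean partner fraction, is close to a constant. Sunday's mean partner fraction, midway between its start and its last reading, is 0.898, which gives 0.0426 h⁻¹.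

**But that belongs to Sunday's catalyst. What about 51 µM?**
No run changes the catalyst, so this is a guess: I scale in proportion and get 0.0640 h⁻¹. I call this the pace: the fraction of the remaining substrate that goes per hour with partner at its full charge, a pseudo-first-order constant.

**Where does control change hands?**
Where the substrate charge equals the partner charge: on my one-to-one assumption, above that crossing the partner fraction falls faster than the substrate fraction, and partner is the limiting reagent. Green stands at 1.21, and red at 0.202. At one pace, then, I rank the flasks by rising substrate charge, with red first.

**Your number for red?**
Red's mean partner fraction is about 0.946, so my reckoning gives 51.6% for red.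

**And if the pace differs between charges?**
Then my number moves, and Sunday's single substrate charge cannot show that.

The forecast gives red > teal > blue > violet > green, with 51% on top (range 42% to 70%), against my 51.6%, and 40% last (range 26% to 46%). Its ground is that “the smallest charge converts best”.

The order comes out as red > teal > blue > violet > green, with red at 60.2% and green at 37.0%. Red stands 9.2 percentage points above the forecast, inside its range. At 12 h, free catalyst is 77.7% of the catalyst charged in red and 42.1% in green. Read back from these results, with each flask's partner fraction midway between its start and 12 h, red's pace is 0.0817 h⁻¹ and green's 0.0496 h⁻¹. The carried 0.0640 h⁻¹ lies between them.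

    substrate + free catalyst ⇌ catalyst intermediate A (K = 17.0 M⁻¹, k = 2.50 M⁻¹ s⁻¹)
    partner + catalyst intermediate A ⇌ catalyst intermediate B (K = 30.0 M⁻¹, k = 1.60 M⁻¹ s⁻¹)
    catalyst intermediate B → by-product + catalyst intermediate C (k = 4.70 s⁻¹)
    catalyst intermediate C → free catalyst + target (k = 0.0380 s⁻¹)
    free catalyst + target ⇌ idle complex (K = 120 M⁻¹, k = 0.00520 M⁻¹ s⁻¹)

Take red with partner cut to 15 mM. Scaling the pace read back for red by the partner charge gives 0.0496 h⁻¹, a mean partner fraction of 0.925, and so 42.3%. The computed flask gives 45.8%.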